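**Plan**
- Retrosynthesis: after removal of all benzyl-type groups, flavanone ring C is opened at C4–C4a (acyl–arene bond). Further cuts follow at C2–O1 (aryl ether), C2–C3 (allyl–carbinol bond), the biaryl bond between ring B C5' and flavone C8, and finally the flavone pyranone.
- Forward: the 8-iodoflavone is built from phloroacetophenone and joined to a ring B boronate by Suzuki coupling. The ring B catechol is then changed to benzyl carbonates, the three-carbon chain and the phloroglucinol ether are attached, and flavanone ring C closes just before global hydrogenolysis.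
- Enabling feature: ring A of the flavanone is a phloroglucinol whose ether oxygen O1 is flanked by two equivalent ortho carbons, each activated by three oxygens. C4–C4a can therefore be made by mild acylation, with no regiochemical choice and with C2 already in place.
- Stereochemistry: C2 comes from a Keck allylation of the ring B aldehyde, which gives the (R)-carbinol, and is inverted once to (S) by Mitsunobu etherification. No later step makes or breaks a bond at C2, and the end game is acidic or neutral, so epimerisation through the chalcone is excluded.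

Key step: step 15

Remark: the target carries no axial descriptor, so the biaryl axis is treated as freely rotating; slowly interconverting rotamers of protected intermediates are expected to converge on deprotection.
Abbreviations: Fl = 5,7-bis(benzyloxy)-2-[3,4-bis(benzyloxy)phenyl]-4-oxo-4H-chromen-8-yl; ArB = 3-Fl-4,5-bis[(benzyloxycarbonyl)oxy]phenyl; Bn = benzyl; MOM = methoxymethyl; Cbz = benzyloxycarbonyl.

**Step 1**
Reactants: 1 2,4,6-trihydroxyacetophenone
Product: 2 1-[2,4-bis(benzyloxy)-6-hydroxyphenyl]ethan-1-one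
Conditions: BnBr (2.1 equiv), K2CO3, DMF, rt to 60 °C
Reagents that add atoms: benzyl bromide, BrCc1ccccc1
Why: Williamson etherification with a carbonate base should stop at the diether, because the last ortho hydroxyl is held in a hydrogen bond to the acetyl carbonyl and is the least nucleophilic.

**Step 2**
Reactants: 2 1-[2,4-bis(benzyloxy)-6-hydroxyphenyl]ethan-1-one
Product: 3 1-[4,6-bis(benzyloxy)-2-hydroxy-3-iodophenyl]ethan-1-one
Conditions: BnMe3N·ICl2 (1.05 equiv), NaHCO3, CH2Cl2–MeOH, rt
Reagents that add atoms: benzyltrimethylammonium dichloroiodate, C[N+](C)(C)Cc1ccccc1.Cl[I-]Cl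
Why: Electrophilic aromatic iodination of the phenol should go ortho to the free hydroxyl (C3), the other open carbon being flanked by two benzyloxy groups; the position would be confirmed by HMBC before going on.

**Step 3**
Reactants: 3 1-[4,6-bis(benzyloxy)-2-hydroxy-3-iodophenyl]ethan-1-one; 4 3,4-bis(benzyloxy)benzaldehyde
Product: 5 (E)-1-[4,6-bis(benzyloxy)-2-hydroxy-3-iodophenyl]-3-[3,4-bis(benzyloxy)phenyl]prop-2-en-1-one
Conditions: KOH (50% aq.), EtOH–THF, rt
Reagents that add atoms: none
Why: Claisen–Schmidt condensation (aldol addition, then dehydration) of the methyl ketone with a non-enolisable aldehyde should give the E-enone, and the aryl iodide and benzyl ethers are inert to hydroxide at room temperature.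

**Step 4**
Reactants: 5 (E)-chalcone
Product: 6 5,7-bis(benzyloxy)-2-[3,4-bis(benzyloxy)phenyl]-8-iodo-4H-chromen-4-one
Conditions: I2 (10 mol%), DMSO, 120 °C
Reagents that add atoms: none
Why: Iodine-catalysed oxidative cyclisation of a 2'-hydroxychalcone in DMSO (oxa-Michael closure and dehydrogenation, DMSO as terminal oxidant) should give the flavone, and since only the hydroxyl next to iodine is free, the halogen must end at C8.

**Step 5**
Reactants: 7 5-bromovanillin
Product: 8 3-bromo-4,5-dihydroxybenzaldehyde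
Conditions: AlCl3, pyridine, CH2Cl2, reflux; then aq. HCl
Reagents that add atoms: none
Why: Lewis-acid demethylation of an aryl methyl ether ortho to a free phenol, in which the aluminium phenoxide activates the neighbouring methoxy group for methyl transfer to pyridine, should leave the aldehyde and the bromide untouched.

**Step 6**
Reactants: 8 3-bromo-4,5-dihydroxybenzaldehyde
Product: 9 3-bromo-4,5-bis(methoxymethoxy)benzaldehyde
Conditions: MOMCl, iPr2NEt, CH2Cl2, 0 °C to rt
Reagents that add atoms: chloromethyl methyl ether, COCCl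
Why: O-alkylation of both phenols as methoxymethyl acetals gives a catechol protection that withstands the two basic palladium steps and can later be removed by acid without touching benzyl ethers.

**Step 7**
Reactants: 9 3-bromo-4,5-bis(methoxymethoxy)benzaldehyde
Product: 10 3,4-bis(methoxymethoxy)-5-(4,4,5,5-tetramethyl-1,3,2-dioxaborolan-2-yl)benzaldehyde
Conditions: B2pin2, Pd(dppf)Cl2 (3 mol%), KOAc, 1,4-dioxane, 90 °C
Reagents that add atoms: bis(pinacolato)diboron, CC1(C)OB(OC1(C)C)B1OC(C)(C)C(C)(C)O1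
Why: Miyaura borylation of the aryl bromide with the weak base KOAc should tolerate the aldehyde and avoid homocoupling.

**Step 8**
Reactants: 6 8-iodoflavone; 10 ring B pinacol boronate
Product: 11 3-Fl-4,5-bis(methoxymethoxy)benzaldehyde
Conditions: Pd(OAc)2 (5 mol%), SPhos (10 mol%), K3PO4, toluene–H2O (10:1), 90 °C
Reagents that add atoms: none
Why: Suzuki–Miyaura cross-coupling with a bulky biarylphosphine should forge the tri-ortho-substituted biaryl bond between flavone C8 and ring B, a substitution pattern well known for 8-iodoflavones and ortho-alkoxyarylboronates.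

**Step 9**
Reactants: 11 3-Fl-4,5-bis(methoxymethoxy)benzaldehyde
Product: 12 3-Fl-4,5-dihydroxybenzaldehyde
Conditions: 3 M aq. HCl, MeOH–THF, 45 °C
Reagents that add atoms: none
Why: Acid-catalysed acetal cleavage should remove both methoxymethyl groups while the benzyl ethers and the flavone stay intact, and the aqueous medium returns the free aldehyde.

**Step 10**
Reactants: 12 3-Fl-4,5-dihydroxybenzaldehyde
Product: 13 3-Fl-4,5-bis[(benzyloxycarbonyl)oxy]benzaldehyde
Conditions: CbzCl (3 equiv), Et3N, CH2Cl2, −10 °C to rt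
Reagents that add atoms: benzyl chloroformate, O=C(Cl)OCc1ccccc1
Why: O-acylation of both phenols with a chloroformate, run with excess reagent so that the second acylation outpaces closure to the cyclic carbonate, should give the electron-poor bis(benzyl carbonate) that later protects C2 against ionisation.

**Step 11**
Reactants: 13 3-Fl-4,5-bis[(benzyloxycarbonyl)oxy]benzaldehyde
Product: 14 (1R)-1-ArB-but-3-en-1-ol
Conditions: (R)-BINOL (20 mol%), Ti(OiPr)4 (10 mol%), 4 Å MS, allylSnBu3, CH2Cl2, −20 °C; aq. NaHCO3 work-up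
Reagents that add atoms: allyltributylstannane, C=CC[Sn](CCCC)(CCCC)CCCC
Why: Keck asymmetric allylation, in which the (R)-BINOL–titanium Lewis acid exposes the Re face of the aryl aldehyde to the allylstannane, should set the carbinol centre as (R) under neutral conditions that spare the aryl carbonates.

**Step 12**
Reactants: 14 (1R)-1-ArB-but-3-en-1-ol; 15 3,5-bis(benzyloxy)phenol
Product: 16 (S)-1-ArB-but-3-enyl 3,5-bis(benzyloxy)phenyl ether
Conditions: PPh3, DIAD, toluene, 0 °C to rt
Reagents that add atoms: none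
Why: Mitsunobu etherification should displace the oxyphosphonium group by the phenol in an SN2 step with inversion, (R) to (S), because the carbonate-bearing ring B destabilises the benzylic cation that would otherwise leak stereochemistry.

**Step 13**
Reactants: 16 (S)-1-ArB-but-3-enyl 3,5-bis(benzyloxy)phenyl ether
Product: 18 (3S)-3-ArB-3-[3,5-bis(benzyloxy)phenoxy]propanal, via vicinal diol 17 (not isolated)
Conditions: OsO4 (2 mol%), NaIO4, 2,6-lutidine, 1,4-dioxane–H2O, rt
Reagents that add atoms: osmium tetroxide, O=[Os](=O)(=O)=O; sodium periodate, [Na+].[O-]I(=O)(=O)=O; water, O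
Why: Lemieux–Johnson oxidative cleavage (dihydroxylation, then periodate glycol fission) should act only on the terminal alkene, the flavone C2–C3 double bond being an electron-poor vinylogous ester, and the lutidine-buffered medium should keep the β-aryloxy aldehyde from eliminating before it is used crude.

**Step 14**
Reactants: 18 (3S)-3-ArB-3-[3,5-bis(benzyloxy)phenoxy]propanal
Product: 19 (3S)-3-ArB-3-[3,5-bis(benzyloxy)phenoxy]propanoic acid
Conditions: NaClO2, NaH2PO4, 2-methyl-2-butene (excess), t-BuOH–THF–H2O, 0 °C to rt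
Reagents that add atoms: sodium chlorite, [Na+].[O-]Cl=O
Why: Pinnick oxidation runs at mildly acidic pH, so neither β-elimination nor carbonate hydrolysis is expected, and excess 2-methyl-2-butene traps hypochlorous acid before it can chlorinate the electron-rich rings.

**Step 15**
Reactants: 19 (3S)-3-ArB-3-[3,5-bis(benzyloxy)phenoxy]propanoic acid
Product: 21 (2S)-2-ArB-5,7-bis(benzyloxy)chroman-4-one, via mixed trifluoroacetic anhydride 20 (not isolated)
Conditions: (CF3CO)2O (1.5 equiv), CH2Cl2, −20 to 0 °C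
Reagents that add atoms: none
Why: Trifluoroacetic anhydride converts the acid into mixed anhydride 20, which ionises (helped by the trifluoroacetic acid released) to an acylium-type electrophile that is attacked by the ring carbon ortho to the aryl ether oxygen and para to a benzyloxy group, after which proton loss restores the arene; this is an intramolecular Friedel–Crafts acylation of the kind long used to turn 3-aryloxypropanoic acids into chroman-4-ones. Ring C closes as a six-membered ring in the exo mode with respect to the acyl C–O multiple bond (6-exo), and C4–C4a is the only skeletal bond formed. No stereocentre is created: C2 was fixed in steps 11 and 12 and none of its bonds is made or broken here, so the (S) configuration should carry through. Regioselectivity needs no control, because the two ortho carbons of the 3,5-bis(benzyloxy)phenoxy ring are equivalent by symmetry and the para carbon cannot reach the acyl group. The selectivity that matters is acylation against acid-induced ionisation of the benzylic C2–O1 bond (the 4'-oxygen lies para to C2) and against intermolecular trifluoroacetylation; the two electron-withdrawing benzyl carbonates on ring B disfavour the benzylic cation, and the three oxygen donors on the attacked ring should let the closure run at or below 0 °C with only a small excess of anhydride.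

**Step 16**
Reactants: 21 (2S)-2-ArB-5,7-bis(benzyloxy)chroman-4-one
Product: 22 target, (2S)-2-{3-[2-(3,4-dihydroxyphenyl)-5,7-dihydroxy-4-oxo-4H-chromen-8-yl]-4,5-dihydroxyphenyl}-5,7-dihydroxychroman-4-one
Conditions: H2 (1 atm), Pd/C (10%), THF–MeOH, rt, stopped at the calculated uptake
Reagents that add atoms: none
Why: Catalytic hydrogenolysis should cleave the six benzyl ethers and both benzyl carbonates (the latter losing CO2 after O–benzyl scission) under neutral conditions, so C2 cannot epimerise through the chalcone, and stopping at the calculated uptake should spare the flavone double bond and the benzylic C2–O1 bond.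

**Compound list**
1 | 2,4,6-trihydroxyacetophenone | CC(=O)c1c(O)cc(O)cc1O | starting material
2 | 1-[2,4-bis(benzyloxy)-6-hydroxyphenyl]ethan-1-one | CC(=O)c1c(O)cc(OCc2ccccc2)cc1OCc1ccccc1 | intermediate
3 | 1-[4,6-bis(benzyloxy)-2-hydroxy-3-iodophenyl]ethan-1-one | CC(=O)c1c(O)c(I)c(OCc2ccccc2)cc1OCc1ccccc1 | intermediate
4 | 3,4-bis(benzyloxy)benzaldehyde | O=Cc1ccc(OCc2ccccc2)c(OCc2ccccc2)c1 | starting material
5 | (E)-1-[4,6-bis(benzyloxy)-2-hydroxy-3-iodophenyl]-3-[3,4-bis(benzyloxy)phenyl]prop-2-en-1-one | O=C(/C=C/c1ccc(OCc2ccccc2)c(OCc2ccccc2)c1)c1c(O)c(I)c(OCc2ccccc2)cc1OCc1ccccc1 | intermediate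
6 | 5,7-bis(benzyloxy)-2-[3,4-bis(benzyloxy)phenyl]-8-iodo-4H-chromen-4-one | O=c1cc(-c2ccc(OCc3ccccc3)c(OCc3ccccc3)c2)oc2c(I)c(OCc3ccccc3)cc(OCc3ccccc3)c12 | intermediate
7 | 5-bromovanillin (3-bromo-4-hydroxy-5-methoxybenzaldehyde) | COc1cc(C=O)cc(Br)c1O | starting material
8 | 3-bromo-4,5-dihydroxybenzaldehyde | O=Cc1cc(O)c(O)c(Br)c1 | intermediate
9 | 3-bromo-4,5-bis(methoxymethoxy)benzaldehyde | O=Cc1cc(OCOC)c(OCOC)c(Br)c1 | intermediate
10 | 3,4-bis(methoxymethoxy)-5-(4,4,5,5-tetramethyl-1,3,2-dioxaborolan-2-yl)benzaldehyde | O=Cc1cc(OCOC)c(OCOC)c(B2OC(C)(C)C(C)(C)O2)c1 | intermediate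
11 | 3-Fl-4,5-bis(methoxymethoxy)benzaldehyde | O=Cc1cc(OCOC)c(OCOC)c(-c2c(OCc3ccccc3)cc(OCc3ccccc3)c3c(=O)cc(-c4ccc(OCc5ccccc5)c(OCc5ccccc5)c4)oc23)c1 | intermediate
12 | 3-Fl-4,5-dihydroxybenzaldehyde | O=Cc1cc(O)c(O)c(-c2c(OCc3ccccc3)cc(OCc3ccccc3)c3c(=O)cc(-c4ccc(OCc5ccccc5)c(OCc5ccccc5)c4)oc23)c1 | intermediate
13 | 3-Fl-4,5-bis[(benzyloxycarbonyl)oxy]benzaldehyde | O=Cc1cc(OC(=O)OCc2ccccc2)c(OC(=O)OCc2ccccc2)c(-c2c(OCc3ccccc3)cc(OCc3ccccc3)c3c(=O)cc(-c4ccc(OCc5ccccc5)c(OCc5ccccc5)c4)oc23)c1 | intermediate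
14 | (1R)-1-ArB-but-3-en-1-ol | C=CC[C@@H](O)c1cc(OC(=O)OCc2ccccc2)c(OC(=O)OCc2ccccc2)c(-c2c(OCc3ccccc3)cc(OCc3ccccc3)c3c(=O)cc(-c4ccc(OCc5ccccc5)c(OCc5ccccc5)c4)oc23)c1 | intermediate
15 | 3,5-bis(benzyloxy)phenol | Oc1cc(OCc2ccccc2)cc(OCc2ccccc2)c1 | starting material
16 | (S)-1-ArB-but-3-enyl 3,5-bis(benzyloxy)phenyl ether | C=CC[C@H](Oc1cc(OCc2ccccc2)cc(OCc2ccccc2)c1)c1cc(OC(=O)OCc2ccccc2)c(OC(=O)OCc2ccccc2)c(-c2c(OCc3ccccc3)cc(OCc3ccccc3)c3c(=O)cc(-c4ccc(OCc5ccccc5)c(OCc5ccccc5)c4)oc23)c1 | intermediate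
17 | (4S)-4-ArB-4-[3,5-bis(benzyloxy)phenoxy]butane-1,2-diol, both C2 epimers | OCC(O)C[C@H](Oc1cc(OCc2ccccc2)cc(OCc2ccccc2)c1)c1cc(OC(=O)OCc2ccccc2)c(OC(=O)OCc2ccccc2)c(-c2c(OCc3ccccc3)cc(OCc3ccccc3)c3c(=O)cc(-c4ccc(OCc5ccccc5)c(OCc5ccccc5)c4)oc23)c1 | intermediate
18 | (3S)-3-ArB-3-[3,5-bis(benzyloxy)phenoxy]propanal | O=CC[C@H](Oc1cc(OCc2ccccc2)cc(OCc2ccccc2)c1)c1cc(OC(=O)OCc2ccccc2)c(OC(=O)OCc2ccccc2)c(-c2c(OCc3ccccc3)cc(OCc3ccccc3)c3c(=O)cc(-c4ccc(OCc5ccccc5)c(OCc5ccccc5)c4)oc23)c1 | intermediate
19 | (3S)-3-ArB-3-[3,5-bis(benzyloxy)phenoxy]propanoic acid | OC(=O)C[C@H](Oc1cc(OCc2ccccc2)cc(OCc2ccccc2)c1)c1cc(OC(=O)OCc2ccccc2)c(OC(=O)OCc2ccccc2)c(-c2c(OCc3ccccc3)cc(OCc3ccccc3)c3c(=O)cc(-c4ccc(OCc5ccccc5)c(OCc5ccccc5)c4)oc23)c1 | intermediate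
20 | mixed anhydride of acid 19 with trifluoroacetic acid | O=C(C[C@H](Oc1cc(OCc2ccccc2)cc(OCc2ccccc2)c1)c1cc(OC(=O)OCc2ccccc2)c(OC(=O)OCc2ccccc2)c(-c2c(OCc3ccccc3)cc(OCc3ccccc3)c3c(=O)cc(-c4ccc(OCc5ccccc5)c(OCc5ccccc5)c4)oc23)c1)OC(=O)C(F)(F)F | intermediate
21 | (2S)-2-ArB-5,7-bis(benzyloxy)chroman-4-one | O=C1C[C@@H](c2cc(OC(=O)OCc3ccccc3)c(OC(=O)OCc3ccccc3)c(-c3c(OCc4ccccc4)cc(OCc4ccccc4)c4c(=O)cc(-c5ccc(OCc6ccccc6)c(OCc6ccccc6)c5)oc34)c2)Oc2cc(OCc3ccccc3)cc(OCc3ccccc3)c21 | intermediate
22 | (2S)-2-{3-[2-(3,4-dihydroxyphenyl)-5,7-dihydroxy-4-oxo-4H-chromen-8-yl]-4,5-dihydroxyphenyl}-5,7-dihydroxychroman-4-one | O=C1C[C@@H](c2cc(O)c(O)c(-c3c(O)cc(O)c4c(=O)cc(-c5ccc(O)c(O)c5)oc34)c2)Oc2cc(O)cc(O)c21 | target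

**Step count**
Total steps: 16. Longest linear sequence: 13 steps (from 1 through steps 1–4 and 8–16).

**Steps most likely to fail**

Step 12 (Mitsunobu etherification). The oxyphosphonium intermediate may ionise and erode the enantiomeric purity, may eliminate to the conjugated aryl diene, or the phenol may pick up a benzyloxycarbonyl group from ring B. The fallback arylates the carbinol oxygen instead of alkylating the phenol, so that no bond at the benzylic carbon is broken. Setting out from 13, Keck allylation with (S)-BINOL in place of (R)-BINOL would give the enantiomeric carbinol, (1S)-1-ArB-but-3-en-1-ol F1. Copper-catalysed oxidative O-arylation of the Chan–Lam type (Cu(OAc)2·H2O, DMAP, 4 Å MS, O2, CH2Cl2, rt) with potassium [3,5-bis(benzyloxy)phenyl]trifluoroborate F2, made from the commercial boronic acid and KHF2, should then proceed with retention and rejoin the route at 16.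

Step 15 (ring closure). Intermolecular trifluoroacetylation of the electron-rich rings, acidolysis of benzyl ethers, or ionisation of the C2–O1 bond may compete with the acylation. The fallback forms the same C4–C4a bond one oxidation level lower and without anhydride or strong acid. Setting out from aldehyde 18, a catalytic mild Lewis acid (Sc(OTf)3, CH2Cl2, −40 °C) should trigger intramolecular Friedel–Crafts hydroxyalkylation of the same ortho carbon to give (2S)-2-ArB-5,7-bis(benzyloxy)chroman-4-ol F3 as a mixture of C4 epimers. Buffered Dess–Martin oxidation (NaHCO3, CH2Cl2, 0 °C) of the benzylic alcohol should then rejoin the route at 21.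

Step 13 (oxidative cleavage). The β-aryloxy aldehyde may lose the aryloxide by elimination, or osmium and periodate may over-oxidise other sites of the molecule. The fallback brings in the carboxyl carbon at the ester level before the ether is made. Setting out from 13, Roskamp homologation with tert-butyl diazoacetate (SnCl2 cat., CH2Cl2, rt) would give tert-butyl 3-ArB-3-oxopropanoate F4. Noyori transfer hydrogenation (RuCl(p-cymene)[(R,R)-TsDPEN], HCO2H–Et3N) would give tert-butyl (3R)-3-ArB-3-hydroxypropanoate F5. Mitsunobu etherification with 15 would give tert-butyl (3S)-3-ArB-3-[3,5-bis(benzyloxy)phenoxy]propanoate F6, and cleavage of the tert-butyl ester (CF3CO2H, CH2Cl2, 0 °C) would rejoin the route at acid 19.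

**Further compounds**
F1 | step 12 | (1S)-1-ArB-but-3-en-1-ol | C=CC[C@H](O)c1cc(OC(=O)OCc2ccccc2)c(OC(=O)OCc2ccccc2)c(-c2c(OCc3ccccc3)cc(OCc3ccccc3)c3c(=O)cc(-c4ccc(OCc5ccccc5)c(OCc5ccccc5)c4)oc23)c1
F2 | step 12 | potassium [3,5-bis(benzyloxy)phenyl]trifluoroborate | [K+].F[B-](F)(F)c1cc(OCc2ccccc2)cc(OCc2ccccc2)c1
F3 | step 15 | (2S)-2-ArB-5,7-bis(benzyloxy)chroman-4-ol, both C4 epimers | OC1C[C@@H](c2cc(OC(=O)OCc3ccccc3)c(OC(=O)OCc3ccccc3)c(-c3c(OCc4ccccc4)cc(OCc4ccccc4)c4c(=O)cc(-c5ccc(OCc6ccccc6)c(OCc6ccccc6)c5)oc34)c2)Oc2cc(OCc3ccccc3)cc(OCc3ccccc3)c21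
F4 | step 13 | tert-butyl 3-ArB-3-oxopropanoate | CC(C)(C)OC(=O)CC(=O)c1cc(OC(=O)OCc2ccccc2)c(OC(=O)OCc2ccccc2)c(-c2c(OCc3ccccc3)cc(OCc3ccccc3)c3c(=O)cc(-c4ccc(OCc5ccccc5)c(OCc5ccccc5)c4)oc23)c1
F5 | step 13 | tert-butyl (3R)-3-ArB-3-hydroxypropanoate | CC(C)(C)OC(=O)C[C@@H](O)c1cc(OC(=O)OCc2ccccc2)c(OC(=O)OCc2ccccc2)c(-c2c(OCc3ccccc3)cc(OCc3ccccc3)c3c(=O)cc(-c4ccc(OCc5ccccc5)c(OCc5ccccc5)c4)oc23)c1
F6 | step 13 | tert-butyl (3S)-3-ArB-3-[3,5-bis(benzyloxy)phenoxy]propanoate | CC(C)(C)OC(=O)C[C@H](Oc1cc(OCc2ccccc2)cc(OCc2ccccc2)c1)c1cc(OC(=O)OCc2ccccc2)c(OC(=O)OCc2ccccc2)c(-c2c(OCc3ccccc3)cc(OCc3ccccc3)c3c(=O)cc(-c4ccc(OCc5ccccc5)c(OCc5ccccc5)c4)oc23)c1
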